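## Retrosynthetic overview

1. Hopeafuran ⇒ (hydrogenolysis, oxidation of the C-α carbinol, desilylation) a trans bis-silyl tetrabenzyl ether that carries the ketone as CH–OSi, so the methine stereocentre C-β is α to a carbonyl only at the end.
2. Feature: the resorcinol ring is bonded through one carbon to benzofuran C3 and through the adjacent carbon to C-β. The bond between these two carbons is shared with the seven-membered ring (C3, C3a, C4, C-α, C-β and the two resorcinol carbons). An ethynyl group on C3 and a 1-silyloxy-3-benzyloxycyclohexa-1,3-diene on C-β therefore close both rings in one intramolecular Alder–Rickert reaction (Diels–Alder, then loss of ethene).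
3. The diene is the silyl dienol ether of a 6-substituted 3-benzyloxycyclohex-2-enone. The α'-enolate of the enone opens an (S,S)-stilbene oxide at the 4-benzyloxybenzylic carbon with inversion, which sets C-β. The epoxide comes from Shi epoxidation of an E-stilbene made by Horner–Wadsworth–Emmons olefination.
4. The 2-aryl-3-alkynylbenzofuran-4-carbaldehyde comes from 3,5-dihydroxybenzonitrile by iodination, Sonogashira coupling, iodocyclisation, a second Sonogashira coupling and nitrile reduction. Ring order: furan ring first, then resorcinol ring and seven-membered ring together.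

Key step: step 15

Remark on labels: C-α is the carbon on benzofuran C4 (carbinol, later the ketone); C-β is the methine carrying the 4-oxygenated phenyl ring, the only stereocentre of the target (S).
Remark (assumption): the L-fructose-derived enantiomer of the Shi ketone is taken as purchasable (or made from L-sorbose); the D-fructose-derived ketone gives (R,R)-epoxides from E-stilbenes, so its enantiomer should give the (S,S)-epoxide.
Remark: the cyclohexenone ring carbon attached to C-β is an epimeric mixture in two intermediates and is erased on dienol ether formation.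

## Route

Step 1
Reactants: 1 3,5-dihydroxybenzonitrile
Product: 2 3,5-bis(benzyloxy)benzonitrile
Conditions: BnBr, K2CO3, DMF, 60 °C
Reagents that add atoms: benzyl bromide, BrCc1ccccc1
Why: Williamson ether synthesis in which both phenols are alkylated by the benzylic bromide under carbonate conditions that leave the nitrile untouched.

Step 2
Reactants: 2 3,5-bis(benzyloxy)benzonitrile
Product: 3 3,5-bis(benzyloxy)-2-iodobenzonitrile
Conditions: NIS, CF3CO2H (cat.), MeCN, rt
Reagents that add atoms: N-iodosuccinimide, O=C1CCC(=O)N1I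
Why: electrophilic aromatic iodination at C2, which is para to one benzyloxy group, ortho to the other and less crowded than C4 between the two ethers, the position at which 3,5-dialkoxybenzoic acid derivatives are halogenated.

Step 3
Reactants: 3 3,5-bis(benzyloxy)-2-iodobenzonitrile; 4 1-(benzyloxy)-4-ethynylbenzene
Product: 5 3,5-bis(benzyloxy)-2-{[4-(benzyloxy)phenyl]ethynyl}benzonitrile
Conditions: PdCl2(PPh3)2 (cat.), CuI (cat.), Et3N, THF, 50 °C
Reagents that add atoms: none
Why: Sonogashira coupling of an aryl iodide whose oxidative addition is helped by the ortho nitrile, with a slim alkyne that tolerates the two flanking groups.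

Step 4
Reactants: 5 3,5-bis(benzyloxy)-2-{[4-(benzyloxy)phenyl]ethynyl}benzonitrile
Product: 6 6-(benzyloxy)-2-[4-(benzyloxy)phenyl]-3-iodo-1-benzofuran-4-carbonitrile
Conditions: I2, NaHCO3, CH2Cl2, rt, dark
Reagents that add atoms: iodine, II
Why: iodocyclisation (electrophilic 5-endo-dig closure) in which the ortho benzyloxy oxygen attacks the iodonium-activated alkyne at the carbon carrying the donor aryl group and iodide removes the benzyl group from the oxonium ion, while the linear nitrile cannot compete as an internal nucleophile.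

Step 5
Reactants: 6 6-(benzyloxy)-2-[4-(benzyloxy)phenyl]-3-iodo-1-benzofuran-4-carbonitrile; 7 ethynyltrimethylsilane
Product: 8 6-(benzyloxy)-2-[4-(benzyloxy)phenyl]-3-[(trimethylsilyl)ethynyl]-1-benzofuran-4-carbonitrile
Conditions: PdCl2(PPh3)2 (cat.), CuI (cat.), Et3N, DMF, 60 °C
Reagents that add atoms: none
Why: Sonogashira coupling at the 3-iodobenzofuran, a reactive heteroaryl iodide, with the silyl group keeping the alkyne masked through the later base steps.

Step 6
Reactants: 8 6-(benzyloxy)-2-[4-(benzyloxy)phenyl]-3-[(trimethylsilyl)ethynyl]-1-benzofuran-4-carbonitrile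
Product: 10 6-(benzyloxy)-2-[4-(benzyloxy)phenyl]-3-[(trimethylsilyl)ethynyl]-1-benzofuran-4-carbaldehyde, via aluminium aldimine 9 (not isolated)
Conditions: i-Bu2AlH, CH2Cl2, −78 °C; then 1 M HCl, 0 °C
Reagents that add atoms: water, O
Why: partial reduction of the nitrile, in which the N-aluminio aldimine takes up no second hydride at low temperature and is hydrolysed to the aldehyde, while the silylalkyne and benzyl ethers are inert.

Step 7
Reactants: 11 4-(benzyloxy)benzyl chloride
Product: 12 diethyl [4-(benzyloxy)benzyl]phosphonate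
Conditions: P(OEt)3, neat, 140 °C
Reagents that add atoms: triethyl phosphite, CCOP(OCC)OCC
Why: Michaelis–Arbuzov reaction of a reactive benzylic chloride, driven by loss of chloroethane.

Step 8
Reactants: 10 6-(benzyloxy)-2-[4-(benzyloxy)phenyl]-3-[(trimethylsilyl)ethynyl]-1-benzofuran-4-carbaldehyde; 12 diethyl [4-(benzyloxy)benzyl]phosphonate
Product: 14 6-(benzyloxy)-2-[4-(benzyloxy)phenyl]-4-{(E)-2-[4-(benzyloxy)phenyl]ethenyl}-3-[(trimethylsilyl)ethynyl]-1-benzofuran, via potassium phosphonate carbanion 13 (not isolated)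
Conditions: 12, KN(SiMe3)2, THF, −78 °C; then 10, −78 °C → rt
Reagents that add atoms: none
Why: Horner–Wadsworth–Emmons olefination, in which benzylic phosphonate anions and aryl aldehydes give E-stilbenes through reversible addition and syn elimination, and the silylamide base does not attack the alkynylsilane.

Step 9
Reactants: 14 6-(benzyloxy)-2-[4-(benzyloxy)phenyl]-4-{(E)-2-[4-(benzyloxy)phenyl]ethenyl}-3-[(trimethylsilyl)ethynyl]-1-benzofuran
Product: 15 {[6-(benzyloxy)-2-[4-(benzyloxy)phenyl]-4-{(2S,3S)-3-[4-(benzyloxy)phenyl]oxiran-2-yl}-1-benzofuran-3-yl]ethynyl}trimethylsilane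
Conditions: L-fructose-derived Shi ketone (0.3 equiv), KHSO5 (Oxone), K2CO3, Bu4NHSO4, MeCN/CH2(OMe)2/aq. Na2B4O7–Na2EDTA, pH 10.5, 0 °C
Reagents that add atoms: potassium peroxymonosulfate (Oxone), [K+].[O-]S(=O)(=O)OO
Why: Shi epoxidation, in which the chiral dioxirane transfers oxygen to the E-olefin through a spiro transition state so that the catalyst enantiomer sets both epoxide carbons as S, the disubstituted olefin should react before the aromatic furan double bond or the alkyne, and the basic medium protects the acid-labile epoxide.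

Step 10
Reactants: 16 cyclohexane-1,3-dione
Product: 17 3-(benzyloxy)cyclohex-2-en-1-one
Conditions: BnOH, p-TsOH (cat.), toluene, reflux, Dean–Stark
Reagents that add atoms: benzyl alcohol, OCc1ccccc1
Why: acid-catalysed enol etherification of the symmetrical dione (vinylogous ester formation) driven by azeotropic removal of water.

Step 11
Reactants: 15 {[6-(benzyloxy)-2-[4-(benzyloxy)phenyl]-4-{(2S,3S)-3-[4-(benzyloxy)phenyl]oxiran-2-yl}-1-benzofuran-3-yl]ethynyl}trimethylsilane; 17 3-(benzyloxy)cyclohex-2-en-1-one
Product: 19 6-(benzyloxy)-2-[4-(benzyloxy)phenyl]-4-{(1R,2R)-2-[4-(benzyloxy)phenyl]-2-[4-(benzyloxy)-2-oxocyclohex-3-en-1-yl]-1-hydroxyethyl}-3-[(trimethylsilyl)ethynyl]-1-benzofuran (mixture of epimers at the ring carbon), via lithium enolate 18 (not isolated)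
Conditions: 17, LiN(i-Pr)2, THF, −78 °C; then 15; then BF3·OEt2, −78 °C; aq. NaHCO3
Reagents that add atoms: none
Why: kinetic α'-deprotonation of the vinylogous ester (Stork–Danheiser regiochemistry) followed by Lewis-acid-assisted SN2-type epoxide opening at the 4-benzyloxybenzylic carbon, the less hindered carbon and the one better able to carry positive charge, so that inversion there sets C-β from the epoxide while C-α keeps its configuration and the new ring stereocentre forms unselectively and is erased in step 13.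

Step 12
Reactants: 19 the γ-hydroxy ketone of step 11
Product: 20 6-(benzyloxy)-2-[4-(benzyloxy)phenyl]-4-{(1R,2R)-2-[4-(benzyloxy)phenyl]-2-[4-(benzyloxy)-2-oxocyclohex-3-en-1-yl]-1-[(tert-butyldimethylsilyl)oxy]ethyl}-3-[(trimethylsilyl)ethynyl]-1-benzofuran (mixture of epimers at the ring carbon)
Conditions: TBSOTf, 2,6-lutidine, CH2Cl2, −78 → 0 °C; aq. NaHCO3
Reagents that add atoms: tert-butyldimethylsilyl trifluoromethanesulfonate, CC(C)(C)[Si](C)(C)OS(=O)(=O)C(F)(F)F
Why: silyl ether formation at the hindered secondary benzylic alcohol with the silyl triflate and a non-nucleophilic pyridine base, any silyl dienol ether formed at the vinylogous ester being hydrolysed back on the bicarbonate work-up.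

Step 13
Reactants: 20 the silyl ether of step 12
Product: 22 6-(benzyloxy)-2-[4-(benzyloxy)phenyl]-4-{(1R,2S)-2-[4-(benzyloxy)phenyl]-2-[4-(benzyloxy)-2-[(tert-butyldimethylsilyl)oxy]cyclohexa-1,3-dien-1-yl]-1-[(tert-butyldimethylsilyl)oxy]ethyl}-3-[(trimethylsilyl)ethynyl]-1-benzofuran, via lithium dienolate 21 (not isolated)
Conditions: LiN(i-Pr)2, THF, −78 °C; TBSCl, DMPU, −78 → 0 °C; pH 7 buffer, Et3N-treated silica
Reagents that add atoms: tert-butyldimethylsilyl chloride, CC(C)(C)[Si](C)(C)Cl
Why: silyl dienol ether formation, in which lithium amide deprotonates a 3-alkoxycyclohex-2-enone at the α' carbon also when that carbon is substituted and O-silylation of the cross-conjugated dienolate gives the 1-silyloxy-3-benzyloxy-1,3-diene, removing the ring stereocentre and leaving C-α and C-β untouched (the C-β descriptor changes from R to S by priority only).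

Step 14
Reactants: 22 the bis-silyl dienol ether of step 13
Product: 23 6-(benzyloxy)-2-[4-(benzyloxy)phenyl]-4-{(1R,2S)-2-[4-(benzyloxy)phenyl]-2-[4-(benzyloxy)-2-[(tert-butyldimethylsilyl)oxy]cyclohexa-1,3-dien-1-yl]-1-[(tert-butyldimethylsilyl)oxy]ethyl}-3-ethynyl-1-benzofuran
Conditions: K2CO3 (0.5 equiv), MeOH/THF, 0 °C, short; pH 7 buffer
Reagents that add atoms: none
Why: protodesilylation, in which methoxide attacks the unhindered alkynyl trimethylsilyl group much faster than the two tert-butyldimethylsilyl ethers, so the terminal alkyne is freed while the dienol ether stays.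

Step 15
Reactants: 23 the 3-ethynylbenzofuran tethered to the silyloxy diene
Product: 25 trans bis-silyl tetrabenzyl ether of the hopeafuran skeleton (C-α R with OTBS in place of C=O, C-β S, resorcinol oxygen next to the ring fusion as OTBS, the other as OBn), via bicyclo[2.2.2]octadiene adduct 24 (not isolated)
Conditions: o-C6H4Cl2 (0.01 M, degassed), BHT, i-Pr2NEt (cat.), 160–180 °C, sealed tube
Reagents that add atoms: none
Why: Proposed new method: on heating, the electron-rich silyloxy diene of 23 adds across the C3-ethynyl group in an intramolecular (4+2) cycloaddition (alkyne carbon on benzofuran C3 to the diene carbon on C-β, terminal alkyne carbon to the benzyloxy-bearing diene terminus) to give bicyclo[2.2.2]octadiene 24, which loses its CH2–CH2 bridge as ethene by retro-(4+2) fragmentation and becomes the arene; the closest known reactions are the Alder–Rickert synthesis of resorcinol ethers from 1,3-dioxygenated cyclohexa-1,3-dienes and activated alkynes, and intramolecular Diels–Alder reactions of unactivated alkynes at 150–250 °C. The seven-membered ring closes as the tether ring of a type 1 intramolecular cycloaddition, in which three of the five tether atoms are the rigid C3–C3a–C4 unit of the benzofuran, and the six-membered ring closes in the same cycloaddition and is aromatised by the cycloreversion. No new stereocentre survives, because the two bridgehead centres of 24 vanish with the ethene and C-α and C-β are spectators that keep their trans relationship. The regiochemistry is fixed by the tether and places the silyloxy group next to the carbon on C-β and the benzyloxy group between the two aromatic CH positions. The step needs cycloaddition to outrun 1,5-hydrogen shifts of the cyclohexadiene and hydrolysis of the dienol ether, which the small terminal alkyne, high dilution, an amine acid scavenger and the lowest workable temperature are meant to secure.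

Step 16
Reactants: 25 the trans bis-silyl tetrabenzyl ether of step 15
Product: 26 tetrabenzyl diol (free C-α carbinol and free resorcinol phenol next to the ring fusion)
Conditions: Bu4NF, THF, 0 °C → rt
Reagents that add atoms: none
Why: fluoride-mediated desilylation, which cleaves both the aryl silyl ether and the secondary benzylic silyl ether while the benzyl ethers stay.

Step 17
Reactants: 26 the tetrabenzyl diol of step 16
Product: 27 pentabenzyl alcohol (all five phenols as benzyl ethers, C-α carbinol free)
Conditions: BnBr, K2CO3, DMF, rt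
Reagents that add atoms: benzyl bromide, BrCc1ccccc1
Why: Williamson etherification, in which carbonate deprotonates only the phenol so that the secondary alcohol is left for the oxidation.

Step 18
Reactants: 27 the pentabenzyl alcohol of step 17
Product: 28 hopeafuran pentabenzyl ether
Conditions: Dess–Martin periodinane, NaHCO3, CH2Cl2, 0 °C → rt
Reagents that add atoms: none
Why: Dess–Martin oxidation under buffered, non-basic conditions, which forms the aryl ketone without enolising the now α-positioned, doubly benzylic C-β stereocentre and removes the auxiliary C-α stereocentre.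

Step 19
Reactants: 28 hopeafuran pentabenzyl ether
Product: 29 hopeafuran
Conditions: H2 (1 atm), Pd/C, EtOAc/MeOH, rt
Reagents that add atoms: none
Why: hydrogenolysis of the five benzyl ethers over palladium under neutral conditions, under which the aryl ketone and the tetrasubstituted benzofuran double bond should persist and C-β is not epimerised.

## Compound list

1 | 3,5-dihydroxybenzonitrile | N#Cc1cc(O)cc(O)c1 | starting material
2 | 3,5-bis(benzyloxy)benzonitrile | N#Cc1cc(OCc2ccccc2)cc(OCc2ccccc2)c1 | intermediate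
3 | 3,5-bis(benzyloxy)-2-iodobenzonitrile | N#Cc1cc(OCc2ccccc2)cc(OCc2ccccc2)c1I | intermediate
4 | 1-(benzyloxy)-4-ethynylbenzene | C#Cc1ccc(OCc2ccccc2)cc1 | starting material
5 | 3,5-bis(benzyloxy)-2-{[4-(benzyloxy)phenyl]ethynyl}benzonitrile | N#Cc1cc(OCc2ccccc2)cc(OCc2ccccc2)c1C#Cc1ccc(OCc2ccccc2)cc1 | intermediate
6 | 6-(benzyloxy)-2-[4-(benzyloxy)phenyl]-3-iodo-1-benzofuran-4-carbonitrile | N#Cc1cc(OCc2ccccc2)cc2oc(-c3ccc(OCc4ccccc4)cc3)c(I)c12 | intermediate
7 | ethynyltrimethylsilane | C#C[Si](C)(C)C | starting material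
8 | 6-(benzyloxy)-2-[4-(benzyloxy)phenyl]-3-[(trimethylsilyl)ethynyl]-1-benzofuran-4-carbonitrile | N#Cc1cc(OCc2ccccc2)cc2oc(-c3ccc(OCc4ccccc4)cc3)c(C#C[Si](C)(C)C)c12 | intermediate
9 | N-(diisobutylalumanyl) aldimine of 10 | CC(C)C[Al](CC(C)C)N=Cc1cc(OCc2ccccc2)cc2oc(-c3ccc(OCc4ccccc4)cc3)c(C#C[Si](C)(C)C)c12 | intermediate
10 | 6-(benzyloxy)-2-[4-(benzyloxy)phenyl]-3-[(trimethylsilyl)ethynyl]-1-benzofuran-4-carbaldehyde | O=Cc1cc(OCc2ccccc2)cc2oc(-c3ccc(OCc4ccccc4)cc3)c(C#C[Si](C)(C)C)c12 | intermediate
11 | 4-(benzyloxy)benzyl chloride | ClCc1ccc(OCc2ccccc2)cc1 | starting material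
12 | diethyl [4-(benzyloxy)benzyl]phosphonate | CCOP(=O)(OCC)Cc1ccc(OCc2ccccc2)cc1 | intermediate
13 | potassium salt of the benzylic carbanion of 12 | CCOP(=O)(OCC)[CH-]c1ccc(OCc2ccccc2)cc1.[K+] | intermediate
14 | E-stilbene: 6-(benzyloxy)-2-[4-(benzyloxy)phenyl]-4-{(E)-2-[4-(benzyloxy)phenyl]ethenyl}-3-[(trimethylsilyl)ethynyl]-1-benzofuran | C[Si](C)(C)C#Cc1c(-c2ccc(OCc3ccccc3)cc2)oc2cc(OCc3ccccc3)cc(/C=C/c3ccc(OCc4ccccc4)cc3)c12 | intermediate
15 | (2S,3S)-epoxide of 14 | C[Si](C)(C)C#Cc1c(-c2ccc(OCc3ccccc3)cc2)oc2cc(OCc3ccccc3)cc([C@@H]3O[C@H]3c3ccc(OCc4ccccc4)cc3)c12 | intermediate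
16 | cyclohexane-1,3-dione | O=C1CCCC(=O)C1 | starting material
17 | 3-(benzyloxy)cyclohex-2-en-1-one | O=C1C=C(OCc2ccccc2)CCC1 | intermediate
18 | lithium 5-(benzyloxy)cyclohexa-1,5-dien-1-olate (α'-enolate of 17) | [Li+].[O-]C1=CCCC(OCc2ccccc2)=C1 | intermediate
19 | γ-hydroxy ketone: C-α (R) carbinol on benzofuran C4, C-β (R by priority) carrying 4-benzyloxyphenyl and the 4-(benzyloxy)-2-oxocyclohex-3-en-1-yl ring (ring carbon epimeric) | C[Si](C)(C)C#Cc1c(-c2ccc(OCc3ccccc3)cc2)oc2cc(OCc3ccccc3)cc([C@H](O)[C@@H](c3ccc(OCc4ccccc4)cc3)C3CCC(OCc4ccccc4)=CC3=O)c12 | intermediate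
20 | tert-butyldimethylsilyl ether of 19 at the C-α oxygen | C[Si](C)(C)C#Cc1c(-c2ccc(OCc3ccccc3)cc2)oc2cc(OCc3ccccc3)cc([C@H](O[Si](C)(C)C(C)(C)C)[C@@H](c3ccc(OCc4ccccc4)cc3)C3CCC(OCc4ccccc4)=CC3=O)c12 | intermediate
21 | lithium cross-conjugated dienolate of 20 | [Li+].C[Si](C)(C)C#Cc1c(-c2ccc(OCc3ccccc3)cc2)oc2cc(OCc3ccccc3)cc([C@H](O[Si](C)(C)C(C)(C)C)[C@@H](c3ccc(OCc4ccccc4)cc3)C3=C([O-])C=C(OCc4ccccc4)CC3)c12 | intermediate
22 | bis-silyl dienol ether with trimethylsilylalkyne (C-α R, C-β S) | C[Si](C)(C)C#Cc1c(-c2ccc(OCc3ccccc3)cc2)oc2cc(OCc3ccccc3)cc([C@H](O[Si](C)(C)C(C)(C)C)[C@@H](c3ccc(OCc4ccccc4)cc3)C3=C(O[Si](C)(C)C(C)(C)C)C=C(OCc4ccccc4)CC3)c12 | intermediate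
23 | key-step precursor: 3-ethynylbenzofuran tethered through C-α (R, OTBS) and C-β (S) to the 1-silyloxy-3-benzyloxycyclohexa-1,3-diene | C#Cc1c(-c2ccc(OCc3ccccc3)cc2)oc2cc(OCc3ccccc3)cc([C@H](O[Si](C)(C)C(C)(C)C)[C@@H](c3ccc(OCc4ccccc4)cc3)C3=C(O[Si](C)(C)C(C)(C)C)C=C(OCc4ccccc4)CC3)c12 | intermediate
24 | bicyclo[2.2.2]octadiene cycloadduct (bridgehead configuration fixed by the tether, not assigned, lost on aromatisation) | CC(C)(C)[Si](C)(C)O[C@H]1c2cc(OCc4ccccc4)cc3oc(-c4ccc(OCc5ccccc5)cc4)c(c23)C2=CC3(OCc4ccccc4)CCC2(C(O[Si](C)(C)C(C)(C)C)=C3)[C@@H]1c1ccc(OCc4ccccc4)cc1 | intermediate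
25 | key-step product: trans bis-silyl tetrabenzyl ether with both new rings (C-α R, C-β S) | CC(C)(C)[Si](C)(C)O[C@H]1c2cc(OCc4ccccc4)cc3oc(-c4ccc(OCc5ccccc5)cc4)c(c23)-c2cc(OCc4ccccc4)cc(O[Si](C)(C)C(C)(C)C)c2[C@@H]1c1ccc(OCc4ccccc4)cc1 | intermediate
26 | tetrabenzyl diol (C-α carbinol and one resorcinol phenol free) | O[C@H]1c2cc(OCc4ccccc4)cc3oc(-c4ccc(OCc5ccccc5)cc4)c(c23)-c2cc(OCc4ccccc4)cc(O)c2[C@@H]1c1ccc(OCc4ccccc4)cc1 | intermediate
27 | pentabenzyl alcohol (C-α R carbinol, C-β S) | O[C@H]1c2cc(OCc4ccccc4)cc3oc(-c4ccc(OCc5ccccc5)cc4)c(c23)-c2cc(OCc4ccccc4)cc(OCc4ccccc4)c2[C@@H]1c1ccc(OCc4ccccc4)cc1 | intermediate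
28 | hopeafuran pentabenzyl ether (C-β S) | O=C1c2cc(OCc4ccccc4)cc3oc(-c4ccc(OCc5ccccc5)cc4)c(c23)-c2cc(OCc4ccccc4)cc(OCc4ccccc4)c2[C@@H]1c1ccc(OCc4ccccc4)cc1 | intermediate
29 | hopeafuran | O=C1c2cc(O)cc3oc(-c4ccc(O)cc4)c(c23)-c2cc(O)cc(O)c2[C@@H]1c1ccc(O)cc1 | target

## Step count and risks

Total step count: 19 (17 in the main line, plus step 7 and step 10 for the two side fragments).
Longest linear sequence: 17 steps (steps 1–6, 8, 9, 11–19) from 3,5-dihydroxybenzonitrile.

Steps most likely to fail:

1. Step 15 (the proposed new method). The cycloaddition of the unactivated arylalkyne may be slower than 1,5-hydrogen shifts in the cyclohexadiene or than thermal decay of the dienol ether, so the diene would be scrambled before the two bonds form. The fallback uses known chemistry and carries the resorcinol ring in as an arene. It sets out from 6. Suzuki–Miyaura coupling with 3,5-bis(benzyloxy)phenylboronic acid (Pd(PPh3)4, K2CO3, dioxane/H2O, 90 °C) should give 6-(benzyloxy)-2-[4-(benzyloxy)phenyl]-3-[3,5-bis(benzyloxy)phenyl]-1-benzofuran-4-carbonitrile F1. Reduction with i-Bu2AlH and acidic work-up should give the corresponding 4-carbaldehyde F2. Horner–Wadsworth–Emmons olefination with 12 should give the E-stilbene F3, and Shi epoxidation with the same L-fructose-derived ketone the (2S,3S)-epoxide F4. Treatment of F4 with BF3·OEt2 in CH2Cl2 at −78 °C should close the seven-membered ring by intramolecular Friedel–Crafts attack of the resorcinol ortho carbon on the 4-benzyloxybenzylic epoxide carbon with inversion. This gives the trans alcohol and comes back to the route at 27.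

2. Step 11. The Lewis acid may ionise the 4-benzyloxyphenyl epoxide faster than the enolate captures it, which would lead to a 1,2-shift to carbonyl compounds or to partial loss of inversion at C-β. Any C-β epimer formed is a diastereomer and can be removed. The fallback replaces the anionic opening by a Mukaiyama-type alkylation with silyl transfer. It sets out from 17 and 15. Compound 17 is converted with LiN(i-Pr)2 and TBSCl/DMPU into its cross-conjugated silyl dienol ether, {[5-(benzyloxy)cyclohexa-1,5-dien-1-yl]oxy}(tert-butyl)dimethylsilane F5. An excess of this neutral nucleophile is combined with 15 and catalytic TBSOTf in CH2Cl2 at −78 °C, so that the silyl group ends on the C-α oxygen. The fallback comes back to the route at 20 and bypasses 19.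

3. Step 9. The acid- and water-labile 4-benzyloxyphenyl epoxide may be hydrolysed in the aqueous medium, or the dioxirane may also oxidise the electron-rich benzofuran double bond. The fallback builds the epoxide under anhydrous basic conditions by asymmetric sulfur-ylide (Corey–Chaykovsky-type) epoxidation and bypasses 14. It sets out from 10 and 11. Compound 11 is alkylated onto (2R,5R)-2,5-dimethylthiolane (AgBF4, CH2Cl2) to give (2R,5R)-1-[4-(benzyloxy)benzyl]-2,5-dimethylthiolan-1-ium tetrafluoroborate F6. This C2-symmetric sulfide is expected to give the (S,S) sense with benzyl ylides; the antipodal sulfide would be used if the sense proves opposite. Deprotonation of F6 with LiN(SiMe3)2 in THF at −78 °C and addition of 10 should give the trans epoxide, and the fallback comes back to the route at 15.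

## Further compounds

F1 | step 15 | 6-(benzyloxy)-2-[4-(benzyloxy)phenyl]-3-[3,5-bis(benzyloxy)phenyl]-1-benzofuran-4-carbonitrile | N#Cc1cc(OCc2ccccc2)cc2oc(-c3ccc(OCc4ccccc4)cc3)c(-c3cc(OCc4ccccc4)cc(OCc4ccccc4)c3)c12
F2 | step 15 | 6-(benzyloxy)-2-[4-(benzyloxy)phenyl]-3-[3,5-bis(benzyloxy)phenyl]-1-benzofuran-4-carbaldehyde | O=Cc1cc(OCc2ccccc2)cc2oc(-c3ccc(OCc4ccccc4)cc3)c(-c3cc(OCc4ccccc4)cc(OCc4ccccc4)c3)c12
F3 | step 15 | 6-(benzyloxy)-2-[4-(benzyloxy)phenyl]-3-[3,5-bis(benzyloxy)phenyl]-4-{(E)-2-[4-(benzyloxy)phenyl]ethenyl}-1-benzofuran | O(Cc1ccccc1)c1ccc(/C=C/c2cc(OCc3ccccc3)cc3oc(-c4ccc(OCc5ccccc5)cc4)c(-c4cc(OCc5ccccc5)cc(OCc5ccccc5)c4)c23)cc1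
F4 | step 15 | 6-(benzyloxy)-2-[4-(benzyloxy)phenyl]-3-[3,5-bis(benzyloxy)phenyl]-4-{(2S,3S)-3-[4-(benzyloxy)phenyl]oxiran-2-yl}-1-benzofuran | O(Cc1ccccc1)c1cc(OCc2ccccc2)cc(c1)-c1c(-c2ccc(OCc3ccccc3)cc2)oc2cc(OCc3ccccc3)cc([C@@H]3O[C@H]3c3ccc(OCc4ccccc4)cc3)c12
F5 | step 11 | {[5-(benzyloxy)cyclohexa-1,5-dien-1-yl]oxy}(tert-butyl)dimethylsilane | CC(C)(C)[Si](C)(C)OC1=CCCC(OCc2ccccc2)=C1
F6 | step 9 | (2R,5R)-1-[4-(benzyloxy)benzyl]-2,5-dimethylthiolan-1-ium tetrafluoroborate | C[C@@H]1CC[C@@H](C)[S+]1Cc1ccc(OCc2ccccc2)cc1.F[B-](F)(F)F
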